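**Retrosynthetic overview**
1. Target ⇐ aryl ketone bis-tosylate: Cα by catalyst-controlled transfer hydrogenation, Cβ from (S)-lactamide by Mitsunobu inversion, phenols unmasked last.
2. Oxolane (the only ring) ⇐ 1,4-diol: final closure by capture of the ring A p-alkoxybenzyl (quinone-methide-type) cation at C2 by the C5 hydroxyl (sets 2,3-trans).
3. 1,4-Diol ⇐ lactol + one aryl Grignard reagent, which opens the lactol (sets C5, cis to the C4 methyl after closure) and builds the side-chain aryl ketone in the same flask.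
4. Lactol ⇐ isoeugenol ether + propanal: oxidative radical C–C coupling at C8 of the propenylarene, then capture of the benzylic cation by oxygen (sets C3 and C4).
5. Ring order: the oxolane is made as a lactol (step 2), opened (step 4) and re-closed as the final ring (step 5).

Assumption and labels: isoeugenol is used as the pure (E)-isomer. Oxolane atoms are O1, C2 (ring A side), C3, C4, C5 (ring B side). Ring A is the central guaiacyl ether ring, ring B the aryl on C5, ring C the aryl of the side chain. Cα is the side-chain carbinol carbon, Cβ the aryloxy-bearing carbon, C8 the methyl-bearing alkene carbon of the propenyl group. Target: oxolane (2R,3R,4R,5S), side chain (Cα R, Cβ R, threo).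

**Step 1**
Reactants: 1 (E)-isoeugenol; 2 (S)-N,N-dimethyllactamide
Product: 3 (2R)-2-{2-methoxy-4-[(1E)-prop-1-enyl]phenoxy}-N,N-dimethylpropanamide
Conditions: PPh3, DIAD, THF, 0 → 23 °C
Reagents that add atoms: none
Why: Mitsunobu etherification of the phenol with the secondary α-hydroxy amide runs by SN2 displacement of the oxyphosphonium, so Cβ is inverted from S to R.

**Step 2**
Reactants: 3 (2R)-2-{2-methoxy-4-[(1E)-prop-1-enyl]phenoxy}-N,N-dimethylpropanamide; 4 propanal
Product: 6 trans-lactol (2R)-2-{4-[(3R,4R)-5-hydroxy-3,4-dimethyloxolan-2-yl]-2-methoxyphenoxy}-N,N-dimethylpropanamide, via cis-lactol 5 (not isolated)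
Conditions: 4 (3 equiv), (2R,5R)-5-benzyl-2-tert-butyl-3-methylimidazolidin-4-one·CF3CO2H (20 mol %), (NH4)2Ce(NO3)6 (2.5 equiv), NaHCO3, H2O, DME, −40 °C; then DBU (0.2 equiv), CH2Cl2, 23 °C
Reagents that add atoms: water, SMILES O
Why: Proposed new method: single-electron oxidation of the catalyst-bound (E)-enamine of 4 gives a 3π-electron radical cation that adds through its open Re face (benzyl group shielding the Si face) to the nucleophilic C8 of the propenyl ether, setting C3 as (3R) through the staggered transition state with the two methyl groups anti, the benzylic radical is oxidised by a second tetravalent cerium to the p-alkoxybenzyl (quinone-methide-type) cation, which is captured by the hydrated aldehyde oxygen to close lactol 5, and DBU then equilibrates the aldehyde α-carbon C4 to the trans-lactol 6; the closest known reaction is the organo-SOMO carbo-oxidation of terminal styrenes with aldehydes under (NH4)2Ce(NO3)6, so the internal alkene and the simple diastereoselection are untested.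

**Step 3**
Reactants: 7 4-bromo-2-methoxyphenol
Product: 8 4-bromo-2-methoxyphenyl 4-methylbenzenesulfonate
Conditions: TsCl, Et3N, DMAP (cat.), CH2Cl2, 0 → 23 °C
Reagents that add atoms: p-toluenesulfonyl chloride, SMILES Cc1ccc(cc1)S(Cl)(=O)=O
Why: O-Sulfonylation of the phenol gives an aryl tosylate that survives Grignard formation and, being electron-withdrawing, later keeps the benzylic carbinols of rings B and C from ionising.

**Step 4**
Reactants: 6 trans-lactol; 8 4-bromo-2-methoxyphenyl 4-methylbenzenesulfonate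
Product: 10 diol ketone (2R)-2-{4-[(2R,3R,4S)-1,4-dihydroxy-4-(3-methoxy-4-tosyloxyphenyl)-2,3-dimethylbutyl]-2-methoxyphenoxy}-1-(3-methoxy-4-tosyloxyphenyl)propan-1-one, via arylmagnesium bromide 9 (not isolated)
Conditions: 8 (3.5 equiv), Mg, LiCl, THF, 23 °C; then 6, THF, −78 → 23 °C; aq. NH4Cl
Reagents that add atoms: none
Why: LiCl-assisted magnesium insertion gives Grignard reagent 9, which deprotonates the lactol, adds to its open-chain aldehyde tautomer under Felkin–Anh control (aryl anti to the C3 branch, giving the carbinol syn to the C4 methyl, 5S) and converts the tertiary amide into the aryl ketone on hydrolysis, while C2 stays an epimer mixture that converges in step 5.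

**Step 5**
Reactants: 10 diol ketone
Product: 11 oxolane ketone (2R)-2-{2-methoxy-4-[(2R,3R,4R,5S)-5-(3-methoxy-4-tosyloxyphenyl)-3,4-dimethyloxolan-2-yl]phenoxy}-1-(3-methoxy-4-tosyloxyphenyl)propan-1-one
Conditions: p-TsOH·H2O (10 mol %), CH2Cl2, 0 → 23 °C
Reagents that add atoms: none
Why: In this acid-catalysed SN1 cycloetherification only the electron-rich p-alkoxybenzylic C2 carbinol ionises (the ring B carbinol is deactivated by its para tosyloxy group) to a quinone-methide-type cation that the C5 hydroxyl captures with the aryl group trans to the C3 methyl (A(1,3)-minimised attack and also the thermodynamic outcome of the reversible ionisation), so both C2 epimers give (2R).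

**Step 6**
Reactants: 11 oxolane ketone
Product: 12 bis-tosylate (1R,2R)-2-{2-methoxy-4-[(2R,3R,4R,5S)-5-(3-methoxy-4-tosyloxyphenyl)-3,4-dimethyloxolan-2-yl]phenoxy}-1-(3-methoxy-4-tosyloxyphenyl)propan-1-ol
Conditions: RuCl(p-cymene)[(S,S)-TsDPEN] (2 mol %), HCO2H/Et3N (5:2), EtOAc, 30 °C
Reagents that add atoms: none
Why: In this Noyori asymmetric transfer hydrogenation the (S,S)-catalyst delivers hydride to the aryl-ketone face that gives the (R)-carbinol (R by CIP because Cβ outranks the aryl group), which is also the Felkin–Anh (polar) preference of the (R)-α-aryloxy ketone, so the threo (Cα R, Cβ R) alcohol results.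

**Step 7**
Reactants: 12 bis-tosylate
Product: 13 target (1R,2R)-1-(4-hydroxy-3-methoxyphenyl)-2-{4-[(2R,3R,4R,5S)-5-(4-hydroxy-3-methoxyphenyl)-3,4-dimethyloxolan-2-yl]-2-methoxyphenoxy}propan-1-ol
Conditions: Mg (turnings), MeOH, 23 °C, sonication; aq. NH4Cl
Reagents that add atoms: none
Why: Reductive desulfonylation by single-electron transfer from Mg in MeOH cleaves both aryl S–O bonds under non-acidic conditions that leave the benzylic ether and carbinol stereocentres untouched.

**Compound list**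
1 | (E)-isoeugenol, 2-methoxy-4-[(1E)-prop-1-enyl]phenol | COc1cc(/C=C/C)ccc1O | starting material
2 | (S)-N,N-dimethyllactamide, (2S)-2-hydroxy-N,N-dimethylpropanamide | C[C@H](O)C(=O)N(C)C | starting material
3 | (2R)-2-{2-methoxy-4-[(1E)-prop-1-enyl]phenoxy}-N,N-dimethylpropanamide | C[C@@H](Oc1ccc(/C=C/C)cc1OC)C(=O)N(C)C | intermediate
4 | propanal | CCC=O | starting material
5 | cis-lactol (2R)-2-{4-[(3R,4S)-5-hydroxy-3,4-dimethyloxolan-2-yl]-2-methoxyphenoxy}-N,N-dimethylpropanamide; oxolane C2 and anomeric carbon are epimer mixtures | CN(C)C(=O)[C@@H](C)Oc1ccc(C2OC(O)[C@@H](C)[C@H]2C)cc1OC | intermediate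
6 | trans-lactol (2R)-2-{4-[(3R,4R)-5-hydroxy-3,4-dimethyloxolan-2-yl]-2-methoxyphenoxy}-N,N-dimethylpropanamide; oxolane C2 and anomeric carbon are epimer mixtures | CN(C)C(=O)[C@@H](C)Oc1ccc(C2OC(O)[C@H](C)[C@H]2C)cc1OC | intermediate
7 | 4-bromo-2-methoxyphenol | COc1cc(Br)ccc1O | starting material
8 | 4-bromo-2-methoxyphenyl 4-methylbenzenesulfonate | COc1cc(Br)ccc1OS(=O)(=O)c1ccc(C)cc1 | intermediate
9 | [3-methoxy-4-(tosyloxy)phenyl]magnesium bromide | COc1cc([Mg]Br)ccc1OS(=O)(=O)c1ccc(C)cc1 | intermediate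
10 | diol ketone (2R)-2-{4-[(2R,3R,4S)-1,4-dihydroxy-4-(3-methoxy-4-tosyloxyphenyl)-2,3-dimethylbutyl]-2-methoxyphenoxy}-1-(3-methoxy-4-tosyloxyphenyl)propan-1-one; butyl C1 epimeric | COc1cc(C(=O)[C@@H](C)Oc2ccc(C(O)[C@H](C)[C@@H](C)[C@H](O)c3ccc(OS(=O)(=O)c4ccc(C)cc4)c(OC)c3)cc2OC)ccc1OS(=O)(=O)c1ccc(C)cc1 | intermediate
11 | oxolane ketone (2R)-2-{2-methoxy-4-[(2R,3R,4R,5S)-5-(3-methoxy-4-tosyloxyphenyl)-3,4-dimethyloxolan-2-yl]phenoxy}-1-(3-methoxy-4-tosyloxyphenyl)propan-1-one | COc1cc(C(=O)[C@@H](C)Oc2ccc([C@@H]3O[C@H](c4ccc(OS(=O)(=O)c5ccc(C)cc5)c(OC)c4)[C@H](C)[C@H]3C)cc2OC)ccc1OS(=O)(=O)c1ccc(C)cc1 | intermediate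
12 | bis-tosylate (1R,2R)-2-{2-methoxy-4-[(2R,3R,4R,5S)-5-(3-methoxy-4-tosyloxyphenyl)-3,4-dimethyloxolan-2-yl]phenoxy}-1-(3-methoxy-4-tosyloxyphenyl)propan-1-ol | COc1cc([C@@H](O)[C@@H](C)Oc2ccc([C@@H]3O[C@H](c4ccc(OS(=O)(=O)c5ccc(C)cc5)c(OC)c4)[C@H](C)[C@H]3C)cc2OC)ccc1OS(=O)(=O)c1ccc(C)cc1 | intermediate
13 | (1R,2R)-1-(4-hydroxy-3-methoxyphenyl)-2-{4-[(2R,3R,4R,5S)-5-(4-hydroxy-3-methoxyphenyl)-3,4-dimethyloxolan-2-yl]-2-methoxyphenoxy}propan-1-ol | COc1cc([C@@H](O)[C@@H](C)Oc2ccc([C@@H]3O[C@H](c4ccc(O)c(OC)c4)[C@H](C)[C@H]3C)cc2OC)ccc1O | target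

**Step count and risk**
Total steps: 7. Longest linear sequence: 6 (steps 1, 2, 4, 5, 6, 7).

The three steps most likely to fail:

Step 2. The oxidative annulation is untested on an internal, electron-rich propenylarene. Tetravalent cerium may oxidise the alkene directly (dimers, nitrate adducts), and the simple diastereoselection that fixes C3 is unknown. Any C3 leakage shows up as a diastereomer, because Cβ is already fixed, and would have to be separated. The fallback sets out from 3 and comes back at 6. Ozonolysis of the propenyl group of 3 (O3, CH2Cl2/MeOH, −78 °C; Me2S) gives (2R)-2-(4-formyl-2-methoxyphenoxy)-N,N-dimethylpropanamide F1. Brown anti-crotylation [(E)-crotyl-B(Ipc)2, the Ipc antipode that gives the (1R,2R) adduct, BF3·OEt2, THF, −78 °C; NaOH/H2O2] fixes C3 through a closed chair transition state and gives (2R)-2-{4-[(1R,2R)-1-hydroxy-2-methylbut-3-enyl]-2-methoxyphenoxy}-N,N-dimethylpropanamide F2. Hydroxyl-directed branched hydroformylation [Rh(CO)2(acac), Ph2P(OMe) as reversibly bound directing group, CO/H2 1:1, THF, 45 °C], then DBU, closes and equilibrates the lactol to 6.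

Step 4. Felkin–Anh control at C5 may be only moderate; the minor C5 epimer would close to the all-trans oxolane. The amide may also be deprotonated at Cβ rather than substituted.

Step 6. The α-branched ketone may reduce slowly, and Cβ could epimerise under the amine/formic acid medium, blurring the threo selectivity. The fallback sets out from 11 and comes back at 12. Chelation-controlled reduction with Zn(BH4)2 (Et2O, −20 °C) gives the erythro alcohol (1S,2R)-2-{2-methoxy-4-[(2R,3R,4R,5S)-5-(3-methoxy-4-tosyloxyphenyl)-3,4-dimethyloxolan-2-yl]phenoxy}-1-(3-methoxy-4-tosyloxyphenyl)propan-1-ol F3. Mitsunobu inversion with 4-nitrobenzoic acid (PPh3, DIAD, THF) gives the threo (1R,2R) 4-nitrobenzoate of the same carbinol F4. Methanolysis (K2CO3, MeOH, 0 °C) gives 12.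

**Further compounds**
F1 | step 2 | (2R)-2-(4-formyl-2-methoxyphenoxy)-N,N-dimethylpropanamide | CN(C)C(=O)[C@@H](C)Oc1ccc(C=O)cc1OC
F2 | step 2 | (2R)-2-{4-[(1R,2R)-1-hydroxy-2-methylbut-3-enyl]-2-methoxyphenoxy}-N,N-dimethylpropanamide | CN(C)C(=O)[C@@H](C)Oc1ccc([C@H](O)[C@H](C)C=C)cc1OC
F3 | step 6 | (1S,2R)-2-{2-methoxy-4-[(2R,3R,4R,5S)-5-(3-methoxy-4-tosyloxyphenyl)-3,4-dimethyloxolan-2-yl]phenoxy}-1-(3-methoxy-4-tosyloxyphenyl)propan-1-ol | COc1cc([C@H](O)[C@@H](C)Oc2ccc([C@@H]3O[C@H](c4ccc(OS(=O)(=O)c5ccc(C)cc5)c(OC)c4)[C@H](C)[C@H]3C)cc2OC)ccc1OS(=O)(=O)c1ccc(C)cc1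
F4 | step 6 | (1R,2R)-2-{2-methoxy-4-[(2R,3R,4R,5S)-5-(3-methoxy-4-tosyloxyphenyl)-3,4-dimethyloxolan-2-yl]phenoxy}-1-(3-methoxy-4-tosyloxyphenyl)propyl 4-nitrobenzoate | COc1cc([C@@H](OC(=O)c2ccc(cc2)[N+](=O)[O-])[C@@H](C)Oc2ccc([C@@H]3O[C@H](c4ccc(OS(=O)(=O)c5ccc(C)cc5)c(OC)c4)[C@H](C)[C@H]3C)cc2OC)ccc1OS(=O)(=O)c1ccc(C)cc1
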